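**Retrosynthetic overview**
1. Target 14 ⇐ 7‑O‑MOM flavone 13 by acetal cleavage.
2. Ring C of 13 ⇐ O1–C8a bond: the enol oxygen of 1,3‑diketone 12 displaces one of the two equivalent ortho‑OMe groups (new photoredox cation‑radical SNAr).
3. 12 ⇐ C2–C3 bond: Claisen condensation of acetophenone 9 with methyl 3,4‑dimethoxybenzoate 10 (ring B bought).
4. 9 ⇐ C4–C4a bond: ortho‑lithiation/acylation of the mirror‑symmetric pentaoxygenated arene 6. Arene 6 ⇐ 2,6‑dimethoxyphenol 1 by MOM protection, double bromination and double CuBr‑catalysed methoxylation.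
5. Ring order: rings A and B come from commercial arenes; ring C is closed last.

Assumption: the target is an achiral flavone with no stereocentre, so there is no enantiomer to control and the route only has to deliver the correct constitution.

**Step 1**
Reactants: 1 2,6‑dimethoxyphenol
Product: 2 1,3‑dimethoxy‑2‑(methoxymethoxy)benzene
Conditions: MOMCl (1.3 equiv), K2CO3 (2 equiv), DMF, 0 °C to rt
Reagents that add atoms: chloromethyl methyl ether (MOMCl), COCCl
Why: Williamson‑type O‑alkylation of the phenoxide with the reactive alpha‑chloro ether gives the MOM acetal, a base‑ and organolithium‑stable mask for the future 7‑OH.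

**Step 2**
Reactants: 2 1,3‑dimethoxy‑2‑(methoxymethoxy)benzene
Product: 4 1,5‑dibromo‑2,4‑dimethoxy‑3‑(methoxymethoxy)benzene, via monobromide 3 (not isolated)
Conditions: NBS (2.2 equiv), DMF, 0 to 40 °C, dark
Reagents that add atoms: N‑bromosuccinimide (NBS), O=C1CCC(=O)N1Br
Why: Electrophilic aromatic bromination of a 1,2,3‑trialkoxybenzene goes para to each outer methoxy group (the twisted central alkoxy group barely activates its own para position), so two successive brominations give the symmetric 1,5‑dibromide.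

**Step 3**
Reactants: 4 1,5‑dibromo‑2,4‑dimethoxy‑3‑(methoxymethoxy)benzene
Product: 6 1,2,4,5‑tetramethoxy‑3‑(methoxymethoxy)benzene, via bromo trimethoxy intermediate 5 (not isolated)
Conditions: NaOMe (6 equiv), CuBr (20 mol%), MeOH/DMF, 110 °C
Reagents that add atoms: sodium methoxide, [Na+].[O-]C
Why: Ullmann‑type C–O coupling, in which CuBr‑catalysed substitution of electron‑rich aryl bromides by methoxide is a standard entry to polymethoxybenzenes, converts both C–Br bonds and completes the symmetric ring A.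

**Step 4**
Reactants: 6 1,2,4,5‑tetramethoxy‑3‑(methoxymethoxy)benzene
Product: 9 1‑[2,3,5,6‑tetramethoxy‑4‑(methoxymethoxy)phenyl]ethan‑1‑one, via aryllithium 7 (not isolated), via tetrahedral lithium adduct 8 (not isolated)
Conditions: n‑BuLi (1.15 equiv), TMEDA, THF, 0 °C; then MeC(O)N(OMe)Me, −78 to 0 °C; then H2O
Reagents that add atoms: N‑methoxy‑N‑methylacetamide, CC(=O)N(C)OC
Why: Directed ortho‑metalation at the only ring C–H, which is flanked by two methoxy groups, followed by Weinreb amide acylation, where the chelated tetrahedral adduct prevents over‑addition.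

**Step 5**
Reactants: 9 1‑[2,3,5,6‑tetramethoxy‑4‑(methoxymethoxy)phenyl]ethan‑1‑one; 10 methyl 3,4‑dimethoxybenzoate
Product: 12 1‑(3,4‑dimethoxyphenyl)‑3‑[2,3,5,6‑tetramethoxy‑4‑(methoxymethoxy)phenyl]propane‑1,3‑dione, via sodium diketonate 11 (not isolated)
Conditions: NaH (3 equiv), THF, reflux; then AcOH
Reagents that add atoms: none
Why: Crossed Claisen condensation, in which the methyl ketone enolate attacks the non‑enolisable aryl ester and irreversible formation of the sodium 1,3‑diketonate drives the reaction, while the hindered ketone cannot self‑condense.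

**Step 6**
Reactants: 12 1‑(3,4‑dimethoxyphenyl)‑3‑[2,3,5,6‑tetramethoxy‑4‑(methoxymethoxy)phenyl]propane‑1,3‑dione
Product: 13 2‑(3,4‑dimethoxyphenyl)‑5,6,8‑trimethoxy‑7‑(methoxymethoxy)‑4H‑chromen‑4‑one
Conditions: 9‑mesityl‑3,6‑di‑tert‑butyl‑10‑phenylacridinium tetrafluoroborate (5 mol%), ClCH2CH2Cl/CF3CH2OH 4:1 (0.05 M, degassed), 450 nm LEDs, N2, 30 °C
Reagents that add atoms: none
Why: Proposed new method: an intramolecular cation‑radical‑accelerated nucleophilic aromatic substitution in which the photoexcited acridinium (excited‑state reduction potential about +2.0 V vs SCE) oxidises the twisted pentaalkoxyaryl ring A of 12 (estimated +1.4 to +1.6 V) to its radical cation, the enol oxygen of the 1,3‑diketone attacks the OMe‑bearing ortho carbon through a 6‑membered transition state, the resulting cyclohexadienyl radical (spin at the carbon alpha to the ketone) is reduced by the acridinyl radical to a dienolate that expels methoxide (protonated by CF3CH2OH) and rearomatises to the chromone, so the process is redox‑neutral, gives one regioisomer because the two ortho OMe groups are equivalent, and any non‑productive oxidation of the enol or ring B is undone by back electron transfer; the closest known reaction type is the intermolecular acridinium‑photocatalysed ipso‑substitution of methoxyarenes by azoles, amines or cyanide, which has not been run with an enol oxygen nucleophile or used to close a chromone ring.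

**Step 7**
Reactants: 13 2‑(3,4‑dimethoxyphenyl)‑5,6,8‑trimethoxy‑7‑(methoxymethoxy)‑4H‑chromen‑4‑one
Product: 14 2‑(3,4‑dimethoxyphenyl)‑7‑hydroxy‑5,6,8‑trimethoxy‑4H‑chromen‑4‑one
Conditions: HCl (1.25 M in MeOH), 45 °C
Reagents that add atoms: none
Why: Acid‑catalysed transacetalisation (MOM acetal cleavage) in methanol frees the 7‑phenol, while aryl methyl ethers and the chromone are inert to dilute HCl.

**Compound list**
1 | 2,6‑dimethoxyphenol | COc1cccc(OC)c1O | starting material
2 | 1,3‑dimethoxy‑2‑(methoxymethoxy)benzene | COCOc1c(OC)cccc1OC | intermediate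
3 | 1‑bromo‑2,4‑dimethoxy‑3‑(methoxymethoxy)benzene | COCOc1c(OC)ccc(Br)c1OC | intermediate
4 | 1,5‑dibromo‑2,4‑dimethoxy‑3‑(methoxymethoxy)benzene | COCOc1c(OC)c(Br)cc(Br)c1OC | intermediate
5 | 1‑bromo‑2,4,5‑trimethoxy‑3‑(methoxymethoxy)benzene | COCOc1c(OC)c(Br)cc(OC)c1OC | intermediate
6 | 1,2,4,5‑tetramethoxy‑3‑(methoxymethoxy)benzene | COCOc1c(OC)c(OC)cc(OC)c1OC | intermediate
7 | [2,3,5,6‑tetramethoxy‑4‑(methoxymethoxy)phenyl]lithium | [Li]c1c(OC)c(OC)c(OCOC)c(OC)c1OC | intermediate
8 | lithium 1‑[methoxy(methyl)amino]‑1‑[2,3,5,6‑tetramethoxy‑4‑(methoxymethoxy)phenyl]ethan‑1‑olate (racemic, transient) | [Li]OC(C)(N(C)OC)c1c(OC)c(OC)c(OCOC)c(OC)c1OC | intermediate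
9 | 1‑[2,3,5,6‑tetramethoxy‑4‑(methoxymethoxy)phenyl]ethan‑1‑one | CC(=O)c1c(OC)c(OC)c(OCOC)c(OC)c1OC | intermediate
10 | methyl 3,4‑dimethoxybenzoate | COC(=O)c1ccc(OC)c(OC)c1 | starting material
11 | sodium 1‑(3,4‑dimethoxyphenyl)‑3‑[2,3,5,6‑tetramethoxy‑4‑(methoxymethoxy)phenyl]propane‑1,3‑dion‑2‑ide | [Na+].COCOc1c(OC)c(OC)c(C(=O)[CH-]C(=O)c2ccc(OC)c(OC)c2)c(OC)c1OC | intermediate
12 | 1‑(3,4‑dimethoxyphenyl)‑3‑[2,3,5,6‑tetramethoxy‑4‑(methoxymethoxy)phenyl]propane‑1,3‑dione (mainly enol in solution) | COCOc1c(OC)c(OC)c(C(=O)CC(=O)c2ccc(OC)c(OC)c2)c(OC)c1OC | intermediate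
13 | 2‑(3,4‑dimethoxyphenyl)‑5,6,8‑trimethoxy‑7‑(methoxymethoxy)‑4H‑chromen‑4‑one | COCOc1c(OC)c(OC)c2c(=O)cc(-c3ccc(OC)c(OC)c3)oc2c1OC | intermediate
14 | 2‑(3,4‑dimethoxyphenyl)‑7‑hydroxy‑5,6,8‑trimethoxy‑4H‑chromen‑4‑one | COc1ccc(-c2cc(=O)c3c(OC)c(OC)c(O)c(OC)c3o2)cc1OC | target

**Step count and risk**
Total steps: 7. Longest linear sequence: 7 steps, from 2,6‑dimethoxyphenol 1.

The three steps most likely to fail:

Step 3 (double methoxylation of a hindered, electron‑rich dibromide; protodebromination can compete). The fallback sets out from dibromide 4 and comes back at arene 6. Double Miyaura borylation (B2pin2, Pd(dppf)Cl2, KOAc, dioxane, 90 °C) gives 2,2'‑[4,6‑dimethoxy‑5‑(methoxymethoxy)‑1,3‑phenylene]bis(4,4,5,5‑tetramethyl‑1,3,2‑dioxaborolane) F1. Oxidation with H2O2/NaOH in THF at 0 °C gives 4,6‑dimethoxy‑5‑(methoxymethoxy)benzene‑1,3‑diol F2. This is methylated at once (MeI, K2CO3, DMF) to give 6.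

Step 4 (the hindered aryllithium may deprotonate the Weinreb amide instead of adding to it). The fallback sets out from arene 6 and comes back at ketone 9. Aryllithium 7 is generated as before and trapped with acetaldehyde, which is small and very electrophilic, to give after aqueous quench racemic 1‑[2,3,5,6‑tetramethoxy‑4‑(methoxymethoxy)phenyl]ethan‑1‑ol F3. Oxidation with Dess–Martin periodinane (NaHCO3, CH2Cl2) gives 9; the stereocentre of F3 is destroyed in this step.

Step 6 (the proposed new photoredox ring closure; risks are low conversion through back electron transfer, or oxidation at the enol/ring B side). The fallback uses only known chemistry, sets out from ketone 9 and comes back at target 14.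
- BCl3 in CH2Cl2 (−78 to 0 °C) removes the MOM group and, by chelation to the carbonyl, one of the two equivalent ortho methyl ethers, giving 1‑(2,4‑dihydroxy‑3,5,6‑trimethoxyphenyl)ethan‑1‑one F4.
- The non‑chelated 4‑OH is benzylated selectively (BnBr 1.05 equiv, K2CO3, acetone, reflux) to give 1‑[4‑(benzyloxy)‑2‑hydroxy‑3,5,6‑trimethoxyphenyl]ethan‑1‑one F5.
- Claisen–Schmidt condensation with 3,4‑dimethoxybenzaldehyde (KOH, EtOH, rt) gives (E)‑1‑[4‑(benzyloxy)‑2‑hydroxy‑3,5,6‑trimethoxyphenyl]‑3‑(3,4‑dimethoxyphenyl)prop‑2‑en‑1‑one F6.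
- Oxidative cyclisation with catalytic I2 in DMSO at 130 °C gives 7‑(benzyloxy)‑2‑(3,4‑dimethoxyphenyl)‑5,6,8‑trimethoxy‑4H‑chromen‑4‑one F7.
- Hydrogenolysis (H2, Pd/C, EtOAc/MeOH, rt) gives 14.

**Further compounds**
F1 | step 3 | 2,2'‑[4,6‑dimethoxy‑5‑(methoxymethoxy)‑1,3‑phenylene]bis(4,4,5,5‑tetramethyl‑1,3,2‑dioxaborolane) | COCOc1c(OC)c(B2OC(C)(C)C(C)(C)O2)cc(B2OC(C)(C)C(C)(C)O2)c1OC
F2 | step 3 | 4,6‑dimethoxy‑5‑(methoxymethoxy)benzene‑1,3‑diol | COCOc1c(OC)c(O)cc(O)c1OC
F3 | step 4 | 1‑[2,3,5,6‑tetramethoxy‑4‑(methoxymethoxy)phenyl]ethan‑1‑ol (racemic) | CC(O)c1c(OC)c(OC)c(OCOC)c(OC)c1OC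
F4 | step 6 | 1‑(2,4‑dihydroxy‑3,5,6‑trimethoxyphenyl)ethan‑1‑one | CC(=O)c1c(O)c(OC)c(O)c(OC)c1OC
F5 | step 6 | 1‑[4‑(benzyloxy)‑2‑hydroxy‑3,5,6‑trimethoxyphenyl]ethan‑1‑one | CC(=O)c1c(O)c(OC)c(OCc2ccccc2)c(OC)c1OC
F6 | step 6 | (E)‑1‑[4‑(benzyloxy)‑2‑hydroxy‑3,5,6‑trimethoxyphenyl]‑3‑(3,4‑dimethoxyphenyl)prop‑2‑en‑1‑one | COc1ccc(/C=C/C(=O)c2c(O)c(OC)c(OCc3ccccc3)c(OC)c2OC)cc1OC
F7 | step 6 | 7‑(benzyloxy)‑2‑(3,4‑dimethoxyphenyl)‑5,6,8‑trimethoxy‑4H‑chromen‑4‑one | COc1ccc(-c2cc(=O)c3c(OC)c(OC)c(OCc4ccccc4)c(OC)c3o2)cc1OC
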